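**Plan**

- The target is read as epiafzelechin-(4β→8)-epiafzelechin-(4β→8)-epiafzelechin: every unit (2R,3R) and 2,3-cis, both interflavan bonds 3,4-trans. It is reached from its dodecabenzyl ether.
- Cuts: in the top unit C4–C4a (pyran ring C), then C4(top)–C8(middle); the same two cuts in the middle unit; C4–C4a in the bottom unit. All three units then come from one open-chain C2–C3–C4 aldehyde that carries ring B on C2 and ring A as a 3,5-dibenzyloxyphenyl ether on the future O1.
- Enabling feature: C4 of the top unit is a methine bonded to C8 of ring A of the middle unit, to C3 and to C4a of its own ring A. A cation at this carbon is stabilised by the O1- and 5,7-dioxygenated ring A of the middle unit, and the ortho carbon of the top unit's own ring A, tethered through O1–C2–C3, can close ring C onto it.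
- Forward order: aldehyde; ring C of the bottom unit by reductive Friedel–Crafts closure; C8 bromide, lithiation, addition to the aldehyde and cationic closure of ring C of the middle unit; the same three operations again for ring C of the top unit; hydrogenolysis.
- Stereochemistry: C2 and C3 of all units come from one Jacobsen epoxidation of a (Z)-cinnamate and SN2 opening of the cis-epoxide by the phenol. C4 of the middle and top units is set in the ring closures under control of the neighbouring C3.

Key step: step 12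

Remark on the chemistry: the two carbinols made by aryllithium addition are expected as epimer mixtures at the carbinol carbon; one epimer is drawn and both are carried into the ring closure, which erases this centre.

**Route**

Step 1
Reactants: 1 4-(benzyloxy)benzaldehyde; 2 ethyl (diphenoxyphosphoryl)acetate
Product: 3 ethyl (Z)-3-[4-(benzyloxy)phenyl]prop-2-enoate
Conditions: NaH, THF, −78 → 0 °C
Reagents that add atoms: none
Why: The Ando modification of the Horner–Wadsworth–Emmons olefination, in which the diaryl phosphonate makes oxaphosphetane collapse faster than adduct equilibration, should give mainly the (Z)-cinnamate, the minor (E)-isomer being removed by chromatography; no stereocenter is formed.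

Step 2
Reactants: 3 ethyl (Z)-3-[4-(benzyloxy)phenyl]prop-2-enoate
Product: 4 ethyl (2S,3S)-3-[4-(benzyloxy)phenyl]oxirane-2-carboxylate (cis-epoxide)
Conditions: (S,S)-[N,N′-bis(3,5-di-tert-butylsalicylidene)-1,2-cyclohexanediaminato]manganese chloride (5 mol %), 4-phenylpyridine N-oxide (25 mol %), aq. NaOCl (pH 11.3), CH2Cl2, 4 °C
Reagents that add atoms: sodium hypochlorite, [Na+].[O-]Cl
Why: Jacobsen epoxidation of (Z)-cinnamate esters is the established catalytic route to cis-3-arylglycidates, and since the (R,R) catalyst converts ethyl (Z)-cinnamate into the (2R,3R) epoxide, the (S,S) catalyst should set both stereocenters of 4 as (2S,3S) by oxygen transfer to one alkene face, any trans-epoxide from stepwise leakage being separated.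

Step 3
Reactants: 4 ethyl (2S,3S)-3-[4-(benzyloxy)phenyl]oxirane-2-carboxylate; 5 3,5-bis(benzyloxy)phenol
Product: 6 ethyl (2S,3R)-3-[3,5-bis(benzyloxy)phenoxy]-3-[4-(benzyloxy)phenyl]-2-hydroxypropanoate
Conditions: Cs2CO3 (0.3 equiv), DMF, 50 °C
Reagents that add atoms: none
Why: Base-catalysed epoxide opening by a phenoxide is an SN2 reaction that, for 3-arylglycidates, takes place at the benzylic C3, which is activated by the 4-benzyloxyphenyl group and is not alpha to the ester, so inversion at C3 with retention at C2 should turn the cis-epoxide into the (2S,3R) threo hydroxy ether, the arrangement that becomes 2,3-cis in each flavan unit.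

Step 4
Reactants: 6 ethyl (2S,3R)-3-[3,5-bis(benzyloxy)phenoxy]-3-[4-(benzyloxy)phenyl]-2-hydroxypropanoate
Product: 7 ethyl (2S,3R)-2-(benzyloxy)-3-[3,5-bis(benzyloxy)phenoxy]-3-[4-(benzyloxy)phenyl]propanoate
Conditions: BnBr, Ag2O, CH2Cl2, rt, dark
Reagents that add atoms: benzyl bromide, BrCc1ccccc1
Why: Williamson etherification promoted by Ag2O benzylates alpha-hydroxy esters without a strong base, so the alpha stereocenter should not epimerise and the beta-aryloxy group should not be eliminated; no stereocenter is formed.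

Step 5
Reactants: 7 ethyl (2S,3R)-2-(benzyloxy)-3-[3,5-bis(benzyloxy)phenoxy]-3-[4-(benzyloxy)phenyl]propanoate
Product: 8 (2S,3R)-2-(benzyloxy)-3-[3,5-bis(benzyloxy)phenoxy]-3-[4-(benzyloxy)phenyl]propanal
Conditions: i-Bu2AlH (1.05 equiv), CH2Cl2, −78 °C; then MeOH, aq. potassium sodium tartrate
Reagents that add atoms: none
Why: Partial reduction of an alpha-alkoxy ester by i-Bu2AlH at −78 °C stops at the aldehyde because the chelated aluminium hemiacetal survives until the aqueous work-up, and 8 is used without chromatography to avoid epimerisation at C2 and beta-elimination of the phenol.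

Step 6
Reactants: 8 (2S,3R)-2-(benzyloxy)-3-[3,5-bis(benzyloxy)phenoxy]-3-[4-(benzyloxy)phenyl]propanal
Product: 10 tetra-O-benzyl-(−)-epiafzelechin [(2R,3R)-3,5,7-tris(benzyloxy)-2-[4-(benzyloxy)phenyl]chromane], via flavan-4-ol 9 (not isolated)
Conditions: Et3SiH (5 equiv), BF3·OEt2 (0.5 equiv), CH2Cl2 (0.01 M), −78 → −20 °C
Reagents that add atoms: none
Why: The aldehyde complexed by BF3 is attacked by the ortho carbon of the tethered 3,5-dibenzyloxyphenyl ether (intramolecular Friedel–Crafts hydroxyalkylation, six-membered ring), the trioxygenated flavan-4-ol 9 ionises at once and the cation is reduced by Et3SiH (ionic hydrogenation), so C4 ends as a methylene group while C2 and C3 are untouched and the excess silane and the dilution keep the cation from adding to a second molecule.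

Step 7
Reactants: 10 tetra-O-benzyl-(−)-epiafzelechin
Product: 11 8-bromo-tetra-O-benzyl-(−)-epiafzelechin
Conditions: NBS (1.0 equiv), CH2Cl2, −78 → 0 °C
Reagents that add atoms: N-bromosuccinimide, O=C1CCC(=O)N1Br
Why: Electrophilic aromatic bromination of 5,7-dibenzyloxyflavans by N-bromosuccinimide is known to take place at C8, the carbon flanked by the pyran oxygen and the 7-benzyloxy group, before C6, and the singly oxygenated ring B is far less reactive.

Step 8
Reactants: 11 8-bromo-tetra-O-benzyl-(−)-epiafzelechin; 8 (2S,3R)-2-(benzyloxy)-3-[3,5-bis(benzyloxy)phenoxy]-3-[4-(benzyloxy)phenyl]propanal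
Product: 13 dimer-stage carbinol (C8 of the bottom flavan bonded to the carbinol carbon of the open middle unit), via 8-lithioflavan 12 (not isolated)
Conditions: t-BuLi (2.0 equiv), THF, −78 °C; then 8, −78 °C; then H2O
Reagents that add atoms: none
Why: Bromine–lithium exchange with t-BuLi at −78 °C is much faster than attack on the benzyl ethers, and the 2,6-dioxygenated aryllithium 12 adds to the aldehyde in a 1,2-addition that fixes the unit linkage at C8; Felkin–Anh control should favour the drawn 3,4-anti carbinol, but either epimer serves because this centre becomes planar in the next step.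

Step 9
Reactants: 13 dimer-stage carbinol
Product: 14 octa-O-benzyl-epiafzelechin-(4β→8)-epiafzelechin
Conditions: BF3·OEt2 (0.3 equiv), CH2Cl2 (0.005 M), −78 → −40 °C
Reagents that add atoms: none
Why: This is the cationic Friedel–Crafts ring closure of the key step in its simpler version: acid ionises the carbinol next to the trioxygenated ring A of the bottom unit, the ortho carbon of the tethered aryl ether closes pyran ring C of the middle unit, and allylic 1,3-strain in the cation places C3–H in its plane so that attack anti to the C3 benzyloxy group should set C4 as 3,4-trans (4β).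

Step 10
Reactants: 14 octa-O-benzyl-epiafzelechin-(4β→8)-epiafzelechin
Product: 15 8-bromo derivative of 14 (bromine on C8 of the upper unit)
Conditions: NBS (1.0 equiv), CH2Cl2, −78 → −20 °C
Reagents that add atoms: N-bromosuccinimide, O=C1CCC(=O)N1Br
Why: Electrophilic aromatic bromination should again choose the one remaining carbon that lies between a pyran oxygen and a benzyloxy group, C8 of the upper unit, since the two other free ring A carbons of 14 are C6 positions, which the monomer series shows to be distinctly less reactive towards N-bromosuccinimide.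

Step 11
Reactants: 15 8-bromo dimer; 8 (2S,3R)-2-(benzyloxy)-3-[3,5-bis(benzyloxy)phenoxy]-3-[4-(benzyloxy)phenyl]propanal
Product: 17 trimer-stage carbinol (C8 of the middle unit bonded to the carbinol carbon of the open top unit), via 8-lithio dimer 16 (not isolated)
Conditions: t-BuLi (2.0 equiv), THF, −78 °C; then 8 (1.5 equiv), −78 °C; then H2O
Reagents that add atoms: none
Why: As in step 8, bromine–lithium exchange followed by 1,2-addition of the aryllithium to the aldehyde joins C8 of the middle unit to the future C4 of the top unit, the aldehyde being used in excess to consume the valuable aryllithium 16, and the configuration of the new carbinol is again without consequence.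

Step 12
Reactants: 17 trimer-stage carbinol
Product: 18 dodeca-O-benzyl-epiafzelechin-(4β→8)-epiafzelechin-(4β→8)-epiafzelechin
Conditions: BF3·OEt2 (0.3 equiv), CH2Cl2 (0.005 M), −78 → −40 °C
Reagents that add atoms: none
Why: Substoichiometric BF3·OEt2 ionises the carbinol of 17 (both epimers) to a benzylic cation that is delocalised into ring A of the middle unit, whose ring oxygen and two benzyloxy groups sit ortho and para to the cationic carbon, and the ortho carbon of the top unit's tethered 3,5-dibenzyloxyphenyl ether attacks this cation and rearomatises by proton loss, forming C4–C4a. The closest known reactions are the acid-mediated intramolecular Friedel–Crafts alkylation of 3-aryloxy-1-arylpropan-1-ols to 4-arylchromans and the capture of flavan-4-yl cations by phloroglucinol ethers. Pyran ring C of the top unit closes as a six-membered ring, 6-exo-trig at the cationic carbon with the attacking arene π bond inside the new ring. The only new stereocenter, C4 of the top unit, is controlled by C3: allylic 1,3-strain with the ortho oxygens of the cation-bearing ring holds C3–H in the plane of the cation, the ether ring hangs from C2 on one face and adds anti to the C3 benzyloxy group, so the middle unit ends trans to that group (4β) as the target requires. The step needs site selectivity and a preference for ring closure over intermolecular arylation: the two ortho carbons of the ether ring are equivalent, its para carbon cannot reach the cation, ring B offers only carbons meta to its benzyloxy group, the C8 linkage was fixed in step 11, and high dilution disfavours attack by a second molecule. The acid-labile 4-benzyloxybenzylic C2–O bond and the existing interflavan bond should survive because the trioxygenated carbinol ionises at −78 °C with far less acid than they require.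

Step 13
Reactants: 18 dodeca-O-benzyl trimer
Product: 19 epiafzelechin-(4β→8)-epiafzelechin-(4β→8)-epiafzelechin (CNP0191553.1)
Conditions: H2 (1 atm), Pd(OH)2/C, THF/MeOH/H2O, rt
Reagents that add atoms: none
Why: Hydrogenolysis of benzyl ethers over Pd(OH)2/C is the standard last step for perbenzylated proanthocyanidins and should cleave all twelve benzyl groups while leaving the flavan C2–O1 bonds and the two interflavan bonds intact, as is usual for this compound class.

**Compound list**

1 | 4-(benzyloxy)benzaldehyde | O=Cc1ccc(OCc2ccccc2)cc1 | starting material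
2 | ethyl (diphenoxyphosphoryl)acetate | CCOC(=O)CP(=O)(Oc1ccccc1)Oc1ccccc1 | starting material
3 | ethyl (Z)-3-[4-(benzyloxy)phenyl]prop-2-enoate | CCOC(=O)/C=C\c1ccc(OCc2ccccc2)cc1 | intermediate
4 | ethyl (2S,3S)-3-[4-(benzyloxy)phenyl]oxirane-2-carboxylate (cis) | CCOC(=O)[C@H]1O[C@H]1c1ccc(OCc2ccccc2)cc1 | intermediate
5 | 3,5-bis(benzyloxy)phenol | Oc1cc(OCc2ccccc2)cc(OCc2ccccc2)c1 | starting material
6 | ethyl (2S,3R)-3-[3,5-bis(benzyloxy)phenoxy]-3-[4-(benzyloxy)phenyl]-2-hydroxypropanoate | CCOC(=O)[C@@H](O)[C@@H](c1ccc(OCc2ccccc2)cc1)Oc1cc(OCc2ccccc2)cc(OCc2ccccc2)c1 | intermediate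
7 | ethyl (2S,3R)-2-(benzyloxy)-3-[3,5-bis(benzyloxy)phenoxy]-3-[4-(benzyloxy)phenyl]propanoate | CCOC(=O)[C@@H](OCc1ccccc1)[C@@H](c1ccc(OCc2ccccc2)cc1)Oc1cc(OCc2ccccc2)cc(OCc2ccccc2)c1 | intermediate
8 | (2S,3R)-2-(benzyloxy)-3-[3,5-bis(benzyloxy)phenoxy]-3-[4-(benzyloxy)phenyl]propanal | O=C[C@@H](OCc1ccccc1)[C@@H](c1ccc(OCc2ccccc2)cc1)Oc1cc(OCc2ccccc2)cc(OCc2ccccc2)c1 | intermediate
9 | (2R,3R)-3,5,7-tris(benzyloxy)-2-[4-(benzyloxy)phenyl]chroman-4-ol (C4 epimers possible, 4S drawn; not isolated) | O[C@H]1c2c(OCc9ccccc9)cc(OCc9ccccc9)cc2O[C@H](c2ccc(OCc9ccccc9)cc2)[C@@H]1OCc9ccccc9 | intermediate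
10 | (2R,3R)-3,5,7-tris(benzyloxy)-2-[4-(benzyloxy)phenyl]chromane (3,5,7,4′-tetra-O-benzyl-(−)-epiafzelechin) | c1c(OCc9ccccc9)cc(OCc9ccccc9)c2c1O[C@H](c1ccc(OCc9ccccc9)cc1)[C@H](OCc9ccccc9)C2 | intermediate
11 | (2R,3R)-8-bromo-3,5,7-tris(benzyloxy)-2-[4-(benzyloxy)phenyl]chromane | Brc1c(OCc9ccccc9)cc(OCc9ccccc9)c2c1O[C@H](c1ccc(OCc9ccccc9)cc1)[C@H](OCc9ccccc9)C2 | intermediate
12 | [(2R,3R)-3,5,7-tris(benzyloxy)-2-[4-(benzyloxy)phenyl]chroman-8-yl]lithium (not isolated) | [Li]c1c(OCc9ccccc9)cc(OCc9ccccc9)c2c1O[C@H](c1ccc(OCc9ccccc9)cc1)[C@H](OCc9ccccc9)C2 | intermediate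
13 | (1R,2R,3R)-2-(benzyloxy)-3-[3,5-bis(benzyloxy)phenoxy]-3-[4-(benzyloxy)phenyl]-1-[(2R,3R)-3,5,7-tris(benzyloxy)-2-[4-(benzyloxy)phenyl]chroman-8-yl]propan-1-ol (1R epimer drawn, 1S epimer also used) | c1([C@@H](O)[C@@H](OCc9ccccc9)[C@@H](c2ccc(OCc9ccccc9)cc2)Oc2cc(OCc9ccccc9)cc(OCc9ccccc9)c2)c(OCc9ccccc9)cc(OCc9ccccc9)c2c1O[C@H](c1ccc(OCc9ccccc9)cc1)[C@H](OCc9ccccc9)C2 | intermediate
14 | octa-O-benzyl-epiafzelechin-(4β→8)-epiafzelechin (each unit 3,5,7,4′-tetra-O-benzyl, 2R,3R; upper unit 3,4-trans) | c9ccccc9COc1ccc([C@H]2Oc3c(c(OCc9ccccc9)cc(OCc9ccccc9)c3)[C@H](c3c(OCc9ccccc9)cc(OCc9ccccc9)c4c3O[C@H](c3ccc(OCc9ccccc9)cc3)[C@H](OCc9ccccc9)C4)[C@H]2OCc9ccccc9)cc1 | intermediate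
15 | 8-bromo derivative of 14 (bromine on C8 of the upper unit) | c9ccccc9COc1ccc([C@H]2Oc3c(c(OCc9ccccc9)cc(OCc9ccccc9)c3Br)[C@H](c3c(OCc9ccccc9)cc(OCc9ccccc9)c4c3O[C@H](c3ccc(OCc9ccccc9)cc3)[C@H](OCc9ccccc9)C4)[C@H]2OCc9ccccc9)cc1 | intermediate
16 | 8-lithio derivative of 14 (lithium on C8 of the upper unit; not isolated) | c9ccccc9COc1ccc([C@H]2Oc3c(c(OCc9ccccc9)cc(OCc9ccccc9)c3[Li])[C@H](c3c(OCc9ccccc9)cc(OCc9ccccc9)c4c3O[C@H](c3ccc(OCc9ccccc9)cc3)[C@H](OCc9ccccc9)C4)[C@H]2OCc9ccccc9)cc1 | intermediate
17 | carbinol of the open top unit on C8 of the middle unit of 14: (1R,2R,3R)-2-(benzyloxy)-3-[3,5-bis(benzyloxy)phenoxy]-3-[4-(benzyloxy)phenyl]-1-hydroxypropyl group at that carbon (1R epimer drawn, 1S epimer also used) | c9ccccc9COc1ccc([C@H]2Oc3c(c(OCc9ccccc9)cc(OCc9ccccc9)c3[C@@H](O)[C@@H](OCc9ccccc9)[C@@H](c4ccc(OCc9ccccc9)cc4)Oc4cc(OCc9ccccc9)cc(OCc9ccccc9)c4)[C@H](c3c(OCc9ccccc9)cc(OCc9ccccc9)c4c3O[C@H](c3ccc(OCc9ccccc9)cc3)[C@H](OCc9ccccc9)C4)[C@H]2OCc9ccccc9)cc1 | intermediate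
18 | dodeca-O-benzyl-epiafzelechin-(4β→8)-epiafzelechin-(4β→8)-epiafzelechin | c9ccccc9COc1ccc([C@H]2Oc3c(c(OCc9ccccc9)cc(OCc9ccccc9)c3[C@H]3c4c(OCc9ccccc9)cc(OCc9ccccc9)cc4O[C@H](c4ccc(OCc9ccccc9)cc4)[C@@H]3OCc9ccccc9)[C@H](c3c(OCc9ccccc9)cc(OCc9ccccc9)c4c3O[C@H](c3ccc(OCc9ccccc9)cc3)[C@H](OCc9ccccc9)C4)[C@H]2OCc9ccccc9)cc1 | intermediate
19 | epiafzelechin-(4β→8)-epiafzelechin-(4β→8)-epiafzelechin (CNP0191553.1) | Oc1ccc([C@H]2Oc3c(c(O)cc(O)c3[C@H]3c4c(O)cc(O)cc4O[C@H](c4ccc(O)cc4)[C@@H]3O)[C@H](c3c(O)cc(O)c4c3O[C@H](c3ccc(O)cc3)[C@H](O)C4)[C@H]2O)cc1 | target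

**Step count and risks**

Total steps: 13. Longest linear sequence: 13 steps (1 to 19); aldehyde 8 is drawn on three times (steps 6, 8 and 11).

Steps most likely to fail:

1. Step 6 (reductive ring closure of the bottom unit). What may go wrong: silane reduction of the aldehyde before the ring has closed, capture of the flavan-4-yl cation by a second molecule, or reductive opening at C2–O1. Fallback: close the ring by acylation and remove the oxygen afterwards. Setting out from 7, LiOH (THF/H2O, 0 °C) would give the carboxylic acid F1. Trifluoroacetic anhydride (CH2Cl2, 0 °C) would then effect an intramolecular Friedel–Crafts acylation to the cis-3-benzyloxyflavan-4-one F2. NaBH4 (THF/MeOH, 0 °C) would give the flavan-4-ol 9, this time isolated, and Et3SiH with CF3CO2H (CH2Cl2, −20 °C) would reduce it to 10, where the route resumes.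

2. Step 3 (phenol opening of the glycidate). What may go wrong: loss of stereochemical fidelity through a benzylic ion pair (opening with retention), attack at C2, or C-alkylation by the ambident phenoxide. Fallback: carry out the opening on the epoxy alcohol, where phenoxide attack at the benzylic carbon with inversion is the normal course. Setting out from 4, NaBH4 (EtOH, 0 °C) would give the cis-epoxy alcohol F3, and phenol 5 with aq. NaOH (70 °C) would open it to the diol F4. TBSCl with imidazole would protect the primary hydroxyl as the silyl ether F5, NaH and BnBr would give the benzyl ether F6, and Bu4NF would release the primary alcohol F7. Dess–Martin periodinane (NaHCO3, CH2Cl2) would then give 8, where the route resumes.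

3. Step 12 (key ring closure). What may go wrong: poor facial selectivity giving the 3,4-cis epimer at the new C4, loss of the C3 proton from the cation to give an enol ether, or intermolecular arylation. Fallback: form the same interflavan bond in the conventional polarity. Setting out from 10, DDQ and 2-ethoxyethanol (CH2Cl2, rt) would give the 4β-(2-ethoxyethoxy)flavan F8. TMSOTf (catalytic, CH2Cl2, −78 °C) with an excess of dimer 14 would generate the flavan-4-yl cation, which should be captured trans to its C3 substituent by C8 of the upper unit of 14 to give 18, where the route resumes.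

**Further compounds**

F1 | step 6 | (2S,3R)-2-(benzyloxy)-3-[3,5-bis(benzyloxy)phenoxy]-3-[4-(benzyloxy)phenyl]propanoic acid | OC(=O)[C@@H](OCc1ccccc1)[C@@H](c1ccc(OCc2ccccc2)cc1)Oc1cc(OCc2ccccc2)cc(OCc2ccccc2)c1
F2 | step 6 | (2R,3S)-3,5,7-tris(benzyloxy)-2-[4-(benzyloxy)phenyl]chroman-4-one (2,3-cis) | O=C1c2c(OCc9ccccc9)cc(OCc9ccccc9)cc2O[C@H](c2ccc(OCc9ccccc9)cc2)[C@@H]1OCc9ccccc9
F3 | step 3 | [(2R,3S)-3-[4-(benzyloxy)phenyl]oxiran-2-yl]methanol (cis) | OC[C@H]1O[C@H]1c1ccc(OCc2ccccc2)cc1
F4 | step 3 | (2R,3R)-3-[3,5-bis(benzyloxy)phenoxy]-3-[4-(benzyloxy)phenyl]propane-1,2-diol | OC[C@@H](O)[C@@H](c1ccc(OCc2ccccc2)cc1)Oc1cc(OCc2ccccc2)cc(OCc2ccccc2)c1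
F5 | step 3 | (2R,3R)-3-[3,5-bis(benzyloxy)phenoxy]-3-[4-(benzyloxy)phenyl]-1-[(tert-butyldimethylsilyl)oxy]propan-2-ol | CC(C)(C)[Si](C)(C)OC[C@@H](O)[C@@H](c1ccc(OCc2ccccc2)cc1)Oc1cc(OCc2ccccc2)cc(OCc2ccccc2)c1
F6 | step 3 | tert-butyldimethylsilyl ether of (2R,3R)-2-(benzyloxy)-3-[3,5-bis(benzyloxy)phenoxy]-3-[4-(benzyloxy)phenyl]propan-1-ol | CC(C)(C)[Si](C)(C)OC[C@@H](OCc1ccccc1)[C@@H](c1ccc(OCc2ccccc2)cc1)Oc1cc(OCc2ccccc2)cc(OCc2ccccc2)c1
F7 | step 3 | (2R,3R)-2-(benzyloxy)-3-[3,5-bis(benzyloxy)phenoxy]-3-[4-(benzyloxy)phenyl]propan-1-ol | OC[C@@H](OCc1ccccc1)[C@@H](c1ccc(OCc2ccccc2)cc1)Oc1cc(OCc2ccccc2)cc(OCc2ccccc2)c1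
F8 | step 12 | 3,5,7,4′-tetra-O-benzyl-4β-(2-ethoxyethoxy)epiafzelechin (2,3-cis, 3,4-trans) | CCOCCO[C@H]1c2c(OCc9ccccc9)cc(OCc9ccccc9)cc2O[C@H](c2ccc(OCc9ccccc9)cc2)[C@@H]1OCc9ccccc9
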